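**Plan**

- Retrosynthesis: the exocyclic C=C of the quinone methide (dibenzofuran C1 to the aryl-bearing lactone carbon) is traced back to its hydrate, a tertiary carbinol para to the C4 phenol, with all four phenols as methyl ethers. The lactone is then cut at two bonds, aryl C2–O and aryl C1–C(OH), which leaves a dibenzofuran-1,2-yne and 4-methoxyphenylglyoxylate.
- Enabling feature: the five-membered lactone (ring D) has its ring oxygen on C2 and its aryl-bearing carbon on C1, two neighbouring carbons of the substituted benzene ring (ring A) of the dibenzofuran. This vicinal O/C pair is what an aryne accepts in one operation.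
- The aryne precursor (1-SiMe3, 2-OTf) comes from the dibenzofuran-2-ol. The furan (ring B) is cut at the C9a–C9b biaryl bond and the C4a–O ether bond, and the 3-phenyl group at the CH flanked by two alkoxy groups (Negishi).
- Forward: ring A is substituted first (isopropyl ether, phenyl), ring C (3,4-dimethoxyphenol) is attached through oxygen, ring B is closed by oxidative C–C coupling, ring D by the aryne annulation, and demethylation with loss of water ends the route.
- Stereochemistry: the target has no stereocentre. The carbinol centre made in the key step is racemic and becomes sp2 in the last step.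

Key step: step 8

Assumption: the target is drawn with the quinone methide carbonyl at C4 of the dibenzofuran; the tautomer with the carbonyl on the 4-hydroxyphenyl ring is taken to interconvert with it by proton transfer, the drawn form being the one obtained. Dibenzofuran locants are used throughout.

**Step 1**
Reactants: 1 4-chloro-3-methoxyphenol
Product: 2 1-chloro-2-methoxy-4-(propan-2-yloxy)benzene
Conditions: 2-bromopropane, K2CO3, DMF, 60 °C
Reagents that add atoms: 2-bromopropane, CC(C)Br
Why: Williamson ether synthesis on the phenoxide; the isopropyl ether should survive organolithium, palladium and pivalic acid conditions and can later be cleaved beside methyl ethers.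

**Step 2**
Reactants: 2 1-chloro-2-methoxy-4-(propan-2-yloxy)benzene; 3 iodobenzene
Product: 6 3-chloro-2-methoxy-6-(propan-2-yloxy)biphenyl, via aryllithium 4 (not isolated), via arylzinc chloride 5 (not isolated)
Conditions: n-BuLi, THF, −20 → 0 °C; ZnCl2, 0 °C → rt; PhI, Pd(PPh3)4 (3 mol %), 60 °C
Reagents that add atoms: none
Why: Directed ortho-metalation should remove the proton flanked by the two alkoxy groups (doubly coordinated and most acidic, with lithium meta to chlorine so that no aryne can form), and after transmetalation to zinc a Negishi coupling with iodobenzene should proceed while the C–Cl bond stays inert to Pd(PPh3)4.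

**Step 3**
Reactants: 6 3-chloro-2-methoxy-6-(propan-2-yloxy)biphenyl; 7 3,4-dimethoxyphenol
Product: 8 3-(3,4-dimethoxyphenoxy)-2-methoxy-6-(propan-2-yloxy)biphenyl
Conditions: Pd(OAc)2 (3 mol %), tBuXPhos (6 mol %), K3PO4, toluene, 100 °C
Reagents that add atoms: none
Why: Buchwald–Hartwig-type diaryl ether synthesis; bulky di-tert-butylbiarylphosphines are the ligand class that allows C–O reductive elimination with electron-rich aryl chlorides and phenols.

**Step 4**
Reactants: 8 3-(3,4-dimethoxyphenoxy)-2-methoxy-6-(propan-2-yloxy)biphenyl
Product: 9 4,7,8-trimethoxy-3-phenyl-2-(propan-2-yloxy)dibenzofuran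
Conditions: Pd(OAc)2 (5 mol %), K2CO3 (10 mol %), PivOH, air, 120 °C
Reagents that add atoms: none
Why: Intramolecular dehydrogenative biaryl coupling of a diaryl ether (twofold C–H palladation by divalent palladium, air as terminal oxidant); ring A has a single free position ortho to the ether oxygen and ring C should react at its unhindered ortho C–H, which gives the 7,8-dimethoxy pattern.

**Step 5**
Reactants: 9 4,7,8-trimethoxy-3-phenyl-2-(propan-2-yloxy)dibenzofuran
Product: 10 4,7,8-trimethoxy-3-phenyldibenzofuran-2-ol
Conditions: BCl3, CH2Cl2, −78 → 0 °C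
Reagents that add atoms: none
Why: Lewis acid ether cleavage; BCl3 removes a secondary isopropyl aryl ether through the stabilised 2-propyl cation far faster than it touches methyl ethers at low temperature.

**Step 6**
Reactants: 10 4,7,8-trimethoxy-3-phenyldibenzofuran-2-ol
Product: 11 1-bromo-4,7,8-trimethoxy-3-phenyldibenzofuran-2-ol
Conditions: NBS, iPr2NH (10 mol %), CH2Cl2, −20 °C
Reagents that add atoms: N-bromosuccinimide, O=C1CCC(=O)N1Br
Why: Electrophilic aromatic bromination ortho to the phenol; C1 is the only free position ortho to the hydroxyl and is also para to the C4 methoxy group, so it should react ahead of the ring C positions.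

**Step 7**
Reactants: 11 1-bromo-4,7,8-trimethoxy-3-phenyldibenzofuran-2-ol
Product: 14 4,7,8-trimethoxy-3-phenyl-1-(trimethylsilyl)dibenzofuran-2-yl trifluoromethanesulfonate, via silyl ether 12 (not isolated), via lithium phenolate 13 (not isolated)
Conditions: HMDS, THF, 65 °C, then evaporation; n-BuLi, THF, −100 → −78 °C; Tf2O, −100 °C → rt
Reagents that add atoms: hexamethyldisilazane, C[Si](C)(C)N[Si](C)(C)C; trifluoromethanesulfonic anhydride, O=S(=O)(OS(=O)(=O)C(F)(F)F)C(F)(F)F
Why: O-silylation, bromine–lithium exchange and 1,3 O→C silyl shift (retro-Brook rearrangement) should give the ortho-silyl phenolate, which Tf2O sulfonylates; this is the standard one-pot route from ortho-bromophenols to ortho-silylaryl triflates.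

**Step 8**
Reactants: 14 4,7,8-trimethoxy-3-phenyl-1-(trimethylsilyl)dibenzofuran-2-yl trifluoromethanesulfonate; 15 2-(4-methoxyphenyl)-2-oxoacetic acid
Product: 18 racemic 3-hydroxy-3-(4-methoxyphenyl)furan-2(3H)-one fused at C1/C2 of 4,7,8-trimethoxy-3-phenyldibenzofuran (lactone O on C2; carbinol carbon on C1), via potassium carboxylate 16 (not isolated), via dibenzofuran-1,2-yne 17 (not isolated)
Conditions: 15 + KH (2 equiv each), THF, 0 °C; then 14, KF, 18-crown-6, THF, rt → 40 °C; 1 M HCl work-up
Reagents that add atoms: none
Why: Proposed new method: fluoride attacks silicon at C1 and the C2 triflate leaves to give aryne 17; a carboxylate oxygen of 16 then adds to C2 and the resulting C1 aryl anion attacks the neighbouring ketone carbonyl of the aryl glyoxylate ester, so the aryl C2–O and C1–C bonds form in one operation. The closest known reaction types are aryne insertion into carboxylic acids (O-arylation, with capture of the aryl anion by the acyl group to give ortho-hydroxyaryl ketones) and aryne acyl-alkylation by sigma-bond insertion. The lactone ring closes by 5-exo-trig addition of the aryl anion to the ketone, which should outrun the four-membered attack on the ester carbonyl because the ketone is the more electrophilic carbonyl and the five-membered transition state is unstrained. The new carbinol centre forms without control as a racemate, which is harmless because it becomes sp2 in step 9. The step needs oxygen at C2 and the carbanion at C1: the five-membered ring fused at C9b distorts the aryne so that C2 is the flatter, more electrophilic terminus (as in 1,2-naphthalyne, 4,5-indolyne and 4,5-benzofuranyne) and attack at C1 would meet the bay hydrogen on C9, whereas the twisted 3-phenyl group and the inductive pull of the 4-methoxy group work against this and make regiochemistry the main risk. The preformed potassium carboxylate with KF/18-crown-6 in THF leaves no acidic proton, so the aryl anion should close the ring instead of being protonated to the simple aryl ester.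

**Step 9**
Reactants: 18 racemic 3-hydroxy-3-(4-methoxyphenyl)furan-2(3H)-one fused at C1/C2 of 4,7,8-trimethoxy-3-phenyldibenzofuran
Product: 20 CNP0139113.0, via pentahydroxy carbinol 19 (not isolated)
Conditions: BBr3 (10 equiv), CH2Cl2, −78 °C → rt; H2O; 1 M HCl, EtOAc, rt
Reagents that add atoms: none
Why: BBr3 cleavage of the four aryl methyl ethers, after which the doubly benzylic tertiary carbinol, now para to the free C4 phenol, should lose water by acid-promoted 1,6-elimination to the conjugated quinone methide without any change of oxidation level.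

**Compound list**

1 | 4-chloro-3-methoxyphenol | COc1cc(O)ccc1Cl | starting material
2 | 1-chloro-2-methoxy-4-(propan-2-yloxy)benzene | COc1cc(OC(C)C)ccc1Cl | intermediate
3 | iodobenzene | Ic1ccccc1 | starting material
4 | [3-chloro-2-methoxy-6-(propan-2-yloxy)phenyl]lithium | COc1c(Cl)ccc(OC(C)C)c1[Li] | intermediate
5 | [3-chloro-2-methoxy-6-(propan-2-yloxy)phenyl]zinc chloride | COc1c(Cl)ccc(OC(C)C)c1[Zn]Cl | intermediate
6 | 3-chloro-2-methoxy-6-(propan-2-yloxy)biphenyl | COc1c(Cl)ccc(OC(C)C)c1-c1ccccc1 | intermediate
7 | 3,4-dimethoxyphenol | COc1ccc(O)cc1OC | starting material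
8 | 3-(3,4-dimethoxyphenoxy)-2-methoxy-6-(propan-2-yloxy)biphenyl | COc1ccc(Oc2ccc(OC(C)C)c(-c3ccccc3)c2OC)cc1OC | intermediate
9 | 4,7,8-trimethoxy-3-phenyl-2-(propan-2-yloxy)dibenzofuran | COc1cc2oc3c(OC)c(-c4ccccc4)c(OC(C)C)cc3c2cc1OC | intermediate
10 | 4,7,8-trimethoxy-3-phenyldibenzofuran-2-ol | COc1cc2oc3c(OC)c(-c4ccccc4)c(O)cc3c2cc1OC | intermediate
11 | 1-bromo-4,7,8-trimethoxy-3-phenyldibenzofuran-2-ol | COc1cc2oc3c(OC)c(-c4ccccc4)c(O)c(Br)c3c2cc1OC | intermediate
12 | [(1-bromo-4,7,8-trimethoxy-3-phenyldibenzofuran-2-yl)oxy]trimethylsilane | COc1cc2oc3c(OC)c(-c4ccccc4)c(O[Si](C)(C)C)c(Br)c3c2cc1OC | intermediate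
13 | lithium 4,7,8-trimethoxy-3-phenyl-1-(trimethylsilyl)dibenzofuran-2-olate | [Li+].COc1cc2oc3c(OC)c(-c4ccccc4)c([O-])c([Si](C)(C)C)c3c2cc1OC | intermediate
14 | 4,7,8-trimethoxy-3-phenyl-1-(trimethylsilyl)dibenzofuran-2-yl trifluoromethanesulfonate | COc1cc2oc3c(OC)c(-c4ccccc4)c(OS(=O)(=O)C(F)(F)F)c([Si](C)(C)C)c3c2cc1OC | intermediate
15 | 2-(4-methoxyphenyl)-2-oxoacetic acid | COc1ccc(C(=O)C(=O)O)cc1 | starting material
16 | potassium 2-(4-methoxyphenyl)-2-oxoacetate | [K+].COc1ccc(C(=O)C(=O)[O-])cc1 | intermediate
17 | 4,7,8-trimethoxy-3-phenyl-1,2-didehydrodibenzofuran (dibenzofuran-1,2-yne) | COC1=C(c2ccccc2)C#CC2=C1Oc1cc(OC)c(OC)cc12 | intermediate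
18 | racemic 3-hydroxy-3-(4-methoxyphenyl)furan-2(3H)-one fused at C1/C2 of 4,7,8-trimethoxy-3-phenyldibenzofuran (lactone O on C2; carbinol carbon on C1) | COc1ccc(C2(O)C(=O)Oc3c(-c4ccccc4)c(OC)c4oc5cc(OC)c(OC)cc5c4c32)cc1 | intermediate
19 | racemic 3-hydroxy-3-(4-hydroxyphenyl)furan-2(3H)-one fused at C1/C2 of 3-phenyldibenzofuran-4,7,8-triol (pentahydroxy carbinol) | Oc1ccc(C2(O)C(=O)Oc3c(-c4ccccc4)c(O)c4oc5cc(O)c(O)cc5c4c32)cc1 | intermediate
20 | CNP0139113.0: 7,8-dihydroxy-3-phenyldibenzofuran whose ring A is a 4-oxocyclohexadiene (C4=O, C2=C3), with C1 double-bonded to the 4-hydroxyphenyl-bearing carbon of a five-membered lactone that closes through its ring oxygen on C2 | O=C1OC2=C(c3ccccc3)C(=O)c3oc4cc(O)c(O)cc4c3C2=C1c1ccc(O)cc1 | target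

**Totals**

Total step count: 9. Longest linear sequence: 9 steps (1 → 20); 3, 7 and 15 are bought.

**Steps most likely to fail**

Step 8: the carboxylate may add to the wrong aryne terminus (C1 instead of C2), or the aryl anion may be protonated or undergo four-membered acyl transfer before it reaches the ketone. The fallback sets out from phenol 10 and returns at 18. TiCl4-mediated ortho-selective Friedel–Crafts hydroxyalkylation of 10 with ethyl 2-(4-methoxyphenyl)-2-oxoacetate (CH2Cl2, −78 → 0 °C) should put the carbinol carbon on C1, the only free ortho position, to give ethyl 2-hydroxy-2-(2-hydroxy-4,7,8-trimethoxy-3-phenyldibenzofuran-1-yl)-2-(4-methoxyphenyl)acetate F1. TsOH in warm toluene should then close the lactone with loss of ethanol to give 18; steps 6 and 7 are not needed on this path.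

Step 9: ionisation of the tertiary carbinol under BBr3 may lead to lactone cleavage or oligomerisation before the hindered C4 methyl ether has been removed. The fallback sets out from 18 and returns at 20. Ionic hydrogenation (Et3SiH, TFA, CH2Cl2) should remove the tertiary hydroxyl and give the 3-(4-methoxyphenyl)furan-2(3H)-one fused to 4,7,8-trimethoxy-3-phenyldibenzofuran F2. BBr3 then has no ionisable carbinol to contend with and should give the tetrahydroxy 3-H lactone F3. Dehydrogenation of the para-hydroxybenzylic C–H of F3 with one equivalent of chloranil (dioxane, rt) should deliver the quinone methide 20.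

Step 3: C–O reductive elimination from the hindered, electron-rich arylpalladium phenoxide may be slow, so that hydrodechlorination takes over. The fallback sets out from 6 and returns at 8. Palladium-catalysed hydroxylation of the chloride (KOH, Pd2(dba)3, tBuXPhos, dioxane/H2O, 100 °C) should give 2-methoxy-3-phenyl-4-(propan-2-yloxy)phenol F4. Chan–Lam coupling of F4 with 3,4-dimethoxyphenylboronic acid (Cu(OAc)2, pyridine, 4 Å MS, CH2Cl2, air) should give the diaryl ether 8.

**Further compounds**

F1 | step 8 | ethyl 2-hydroxy-2-(2-hydroxy-4,7,8-trimethoxy-3-phenyldibenzofuran-1-yl)-2-(4-methoxyphenyl)acetate | CCOC(=O)C(O)(c1ccc(OC)cc1)c1c(O)c(-c2ccccc2)c(OC)c2oc3cc(OC)c(OC)cc3c12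
F2 | step 9 | racemic 3-(4-methoxyphenyl)furan-2(3H)-one fused at C1/C2 of 4,7,8-trimethoxy-3-phenyldibenzofuran | COc1ccc(C2C(=O)Oc3c(-c4ccccc4)c(OC)c4oc5cc(OC)c(OC)cc5c4c32)cc1
F3 | step 9 | racemic 3-(4-hydroxyphenyl)furan-2(3H)-one fused at C1/C2 of 3-phenyldibenzofuran-4,7,8-triol | Oc1ccc(C2C(=O)Oc3c(-c4ccccc4)c(O)c4oc5cc(O)c(O)cc5c4c32)cc1
F4 | step 3 | 2-methoxy-3-phenyl-4-(propan-2-yloxy)phenol | COc1c(O)ccc(OC(C)C)c1-c1ccccc1
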